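(The runs were computed on assumed constants, and the scatter is random.)

Decide how G should go into D so that the most Z stands at the end: all at once, fed, in portions, or with D fed instead.

| flask | D | G | remark | time |
|---|---|---|---|---|
| east | 0.080 M | 1.5 equiv | run made earlier |  |
| south | 0.11 M | 1.5 equiv | run made earlier |  |
| south-west | 0.18 M | 1.5 equiv | run made earlier |  |
| north-east | 0.080 M | 0.75 equiv | run made earlier |  |
| noon | 0.080 M | 1.50 equiv | everything together at the start | 30 h |
| autumn | 0.080 M (fed, over 12 h) | 1.50 equiv | all else is in the flask from the start; the feed brings no volume worth counting | 30 h |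
| spring | 0.080 M | 1.50 equiv (fed, over 12 h) | all else is in the flask from the start; the feed brings no volume worth counting | 30 h |
| summer | 0.080 M | 1.50 equiv (in portions, 3, over 12 h) | first portion at the start, last at 12 h | 30 h |

| run | time / h | Z / % | D / % |
|---|---|---|---|
| east | 1.33 | 1.7 | 92.8 |
| east | 4.00 | 5.7 | 82.9 |
| east | 6.00 | 8.6 | 79.6 |
| east | 10.0 | 10.2 | 76.0 |
| east | 15.0 | 11.8 | 73.4 |
| east | 20.0 | 10.1 | 72.6 |
| south | 2.00 | 4.2 | 91.3 |
| south | 6.00 | 10.5 | 79.9 |
| south | 10.0 | 7.0 | 77.3 |
| south | 15.0 | 8.3 | 75.3 |
| south | 25.0 | 10.4 | 76.5 |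
| south | 30.0 | 9.8 | 75.7 |
| south-west | 2.00 | 5.3 | 91.4 |
| south-west | 6.00 | 6.8 | 83.2 |
| south-west | 10.0 | 6.9 | 79.6 |
| south-west | 15.0 | 8.4 | 82.6 |
| south-west | 25.0 | 7.6 | 81.1 |
| south-west | 30.0 | 8.4 | 80.2 |
| north-east | 2.50 | 4.8 | 87.0 |
| north-east | 5.00 | 5.8 | 82.3 |
| north-east | 8.00 | 7.8 | 78.5 |
| north-east | 15.0 | 11.9 | 73.7 |
| north-east | 30.0 | 10.6 | 73.1 |

(each reading ± 1 percentage point)

* the flask that comes out highest in amount of Z, in percent of the D charged, or "all alike" when all lie within 1.5 percentage points (noon / autumn / spring / summer / all alike)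
* Z at the end, in percent of the D charged, noon
* Z at the end, in percent of the D charged, autumn
* Z at the end, in percent of the D charged, spring
* Z at the end, in percent of the D charged, summer

- steps thought possible: D <-> E + J; G + E -> Z; 2 G -> X

Keep a ledger of G, taken as the limiting reagent: each Z costs one G and each X costs two, in the steps D ⇌ E + J, G + E → Z and two G → X. Open the east account with 1.5 equiv of G on D at 0.080 M. Z reads 11.8% at 15.0 h and then stops rising, while D and Z together leave 14.8% of the D charged, which you book as E. So enter 7.87% of the G under Z and, assuming that none stays unreacted, the balance, 92.1%, under X.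

Open north-east with half the G. Z reads 11.9% at 15.0 h, the same within the scatter of 1 percentage point, so the X entry absorbs the difference. The two runs average 11.9% of the D charged. Name this z, the dose yield: the Z bought by one dose of G added at once, at this D and between these two charges.

Now count doses. Noon is one dose, so reckon z. Summer has 3 portions 6.00 h apart, and the east readings show 20.4% of its D gone by 6.00 h, more than z, so I count on E refilling between portions. Each summer portion, at 0.500 equiv, is smaller than any dose read, so this step extrapolates. My reckoning for summer is 35.7%, and I take spring, fed over 12 h, at the same figure.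

The forecast names spring, with noon 13%, autumn 9%, spring 22% and summer 19%, and argues: “Feeding G keeps it low, which wastes less and matches G to the E present.”

Spring gives 34.6%, summer 31.2%, noon 10.9% and autumn 5.18%, so spring is highest, and both spring and summer stand above the forecast.

    D ⇌ E + J (K = 0.00470 M, k = 0.0550 /h)
    G + E → Z (k = 21.0 /M/h)
    2 G → X (k = 17.0 /M/h)

Over the first 12 h, spring held G at a mean of 0.0138 M. In dose yields, noon comes to 0.916 z, summer 2.62 z and spring 2.91 z. Spring with a quarter of the G, 0.380 equiv fed the same way, gives 21.1%, which is 1.77 z.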